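A direct plan would turn bis-TBS-protected caffeic acid A1 into its symmetrical diacyl peroxide A2. Under chiral secondary-amine catalysis, A2 would transfer a caffeoyloxy group to the enamine of the saturated aldehyde made in the same flask by iminium hydride reduction of the TBS-protected cinnamaldehyde A3.
The (R)-α-acyloxy aldehyde A4 would then be taken by Pinnick oxidation to the acid A5, and desilylation would end the route.
- The hydride/acyloxylation cascade that forms the C2–O bond would be the weakest step. The only stereocentre would rest on a cascade without precedent, the peroxide can consume both the hydride donor and the amine catalyst, and A4 can racemise through its own enamine.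
- The making and use of peroxide A2 would be weak because a light- and shock-sensitive peroxide of an electron-rich cinnamic acid must be handled, and half of the most valuable fragment returns as A1.
- The passage through A4 and its oxidation would be weak because C1 enters as an aldehyde only to be oxidised again, and a configurationally labile α-acyloxy aldehyde with electron-rich arenes meets an oxidant.

**Retrosynthetic overview**
- C2 (the O-acylated stereocentre) and the benzylic C3H2 are read as the hydrogenation retron of an achiral α-(caffeoyloxy)acrylate. The caffeoyl C=O on the C2 oxygen, part of the target itself, is the group that chelates the chiral rhodium catalyst, and the E/Z mixture converges on one enantiomer.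
- C2=C3 is cut by a Horner–Wadsworth–Emmons olefination between vanillin MOM ether and an α-(caffeoyloxy)phosphonoacetate, itself made by carbenoid O–H insertion of MOM-protected caffeic acid.
- No ring is formed: the guaiacyl ring is bought as vanillin and the catechol ring as caffeic acid.
- C1 stays at the acid oxidation level (tert-butyl ester) throughout, no peroxide and no α-acyloxy aldehyde appear, every caffeoyl unit is used, and three MOM ethers and the tert-butyl ester leave in one acidolysis.

Key step: step 6

Remark (assumption): C2 of the target is (R). The (R,R)-bisphospholane is assumed to give (R) with the enol ester, as it does with the analogous enamides. If the sense proved opposite, the (S,S)-ligand would be used with nothing else changed.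

**Step 1**
Reactants: 1 caffeic acid
Product: 3 (E)-3-[3,4-bis(methoxymethoxy)phenyl]acrylic acid, via methoxymethyl ester 2 (not isolated)
Conditions: MOMCl (3.6 equiv), i-Pr2NEt (5 equiv), CH2Cl2/DMF, 0 °C → rt; then LiOH (3 equiv), THF/H2O, rt; 1 M HCl to pH 4 at 0 °C
Reagents that add atoms: chloromethyl methyl ether (MOMCl), COCCl; lithium hydroxide (one carboxyl oxygen), [Li+].[OH-]
Why: Williamson-type O-alkylation by the α-chloro ether caps all three acidic OH groups, and the acylal-type MOM ester, far more electrophilic than the base-stable aryl MOM ethers, is then saponified selectively.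

**Step 2**
Reactants: 4 tert-butyl 2-(diethoxyphosphoryl)acetate
Product: 5 tert-butyl 2-diazo-2-(diethoxyphosphoryl)acetate
Conditions: NaH (1.05 equiv), THF, 0 °C; then 4-acetamidobenzenesulfonyl azide (1.1 equiv), 0 °C → rt; aqueous work-up
Reagents that add atoms: 4-acetamidobenzenesulfonyl azide, CC(=O)Nc1ccc(cc1)S(=O)(=O)N=[N+]=[N-]
Why: Regitz diazo transfer, in which the sodium enolate of the phosphonoacetate attacks the terminal azide nitrogen and the triazene collapses to the acceptor/acceptor diazo compound and the sulfonamide anion.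

**Step 3**
Reactants: 5 tert-butyl 2-diazo-2-(diethoxyphosphoryl)acetate (1.2 equiv); 3 (E)-3-[3,4-bis(methoxymethoxy)phenyl]acrylic acid (1.0 equiv)
Product: 6 tert-butyl 2-(diethoxyphosphoryl)-2-{[(E)-3-(3,4-bis(methoxymethoxy)phenyl)acryloyl]oxy}acetate (racemic)
Conditions: Rh2(OAc)4 (1 mol %), toluene, 80 °C, slow addition of 5 over 2 h
Reagents that add atoms: none
Why: Dirhodium carbenoid O–H insertion, in which the electrophilic acceptor/acceptor carbenoid from 5 should be intercepted by the carboxylic acid O–H of 3 much faster than by the electron-poor cinnamate C=C or the arenes, giving the α-acyloxy phosphonate with loss of N2.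

**Step 4**
Reactants: 7 vanillin (4-hydroxy-3-methoxybenzaldehyde)
Product: 8 3-methoxy-4-(methoxymethoxy)benzaldehyde
Conditions: MOMCl (1.3 equiv), i-Pr2NEt (2 equiv), CH2Cl2, 0 °C → rt
Reagents that add atoms: chloromethyl methyl ether (MOMCl), COCCl
Why: Standard phenol O-alkylation gives a base-stable acetal that keeps the aldehyde electrophilic for the olefination and later leaves in the same acid step as the other protecting groups.

**Step 5**
Reactants: 6 α-(caffeoyloxy)phosphonoacetate (1.05 equiv); 8 3-methoxy-4-(methoxymethoxy)benzaldehyde (1.0 equiv)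
Product: 9 tert-butyl 2-{[(E)-3-(3,4-bis(methoxymethoxy)phenyl)acryloyl]oxy}-3-[3-methoxy-4-(methoxymethoxy)phenyl]acrylate (E/Z mixture at C2=C3)
Conditions: LiCl (1.5 equiv), DBU (1.1 equiv), THF, −20 → 0 °C; E/Z mixture used as such
Reagents that add atoms: none
Why: Horner–Wadsworth–Emmons olefination under Masamune–Roush conditions, with close precedent for α-acetoxy and α-benzoyloxy phosphonoacetates, should form C2=C3 through the lithium-chelated phosphonate anion, and the E/Z ratio does not matter because step 6 is stereoconvergent.

**Step 6**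
Reactants: 9 enol ester (E/Z mixture)
Product: 10 tert-butyl (R)-2-{[(E)-3-(3,4-bis(methoxymethoxy)phenyl)acryloyl]oxy}-3-[3-methoxy-4-(methoxymethoxy)phenyl]propanoate
Conditions: [Rh(cod)((R,R)-Et-DuPHOS)]BF4 (1 mol %; ligand = 1,2-bis[(2R,5R)-2,5-diethylphospholan-1-yl]benzene), H2 (4 bar), degassed MeOH/CH2Cl2 (4:1), 25 °C, stopped after uptake of one equivalent of H2
Reagents that add atoms: none
Why: Cationic monovalent rhodium bound to the bisphospholane should chelate 9 through the C2=C3 bond and the caffeoyl C=O on the C2 oxygen in a five-membered chelate, add H2 oxidatively, insert the alkene and eliminate reductively, so that both hydrogens reach one face. The closest known reaction type is the rhodium–bisphospholane hydrogenation of α-(acyloxy)acrylates, in which E and Z isomers both lead to the same enantiomer, so the mixture from step 5 converges. No ring is closed. The single stereocentre C2 is set by the C2-symmetric ligand, whose (R,R)-antipode gives (R)-α-amino and (R)-α-hydroxy acid derivatives in this chelation mode and should give (R)-10. The step needs chemoselectivity for the enol-ester alkene over the caffeoyl C=C: only the former can form the chelate, such cationic catalysts leave non-chelating 1,2-disubstituted cinnamates essentially untouched at low pressure, and hydrogen uptake is stopped at one equivalent. The tert-butyl ester, the acetals and the aryl ethers are inert.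

**Step 7**
Reactants: 10 (R)-tert-butyl ester tris-MOM ether
Product: 11 clinopodic acid B [(R)-2-{[(E)-3-(3,4-dihydroxyphenyl)acryloyl]oxy}-3-(4-hydroxy-3-methoxyphenyl)propanoic acid]
Conditions: TFA/CH2Cl2/H2O (10:10:1), 0 °C → rt, Ar, dark; evaporation below 30 °C; reversed-phase chromatography (MeCN/H2O, 0.1% HCO2H)
Reagents that add atoms: none
Why: Acid-catalysed acetal cleavage of the three aryl MOM ethers and acidolysis of the tert-butyl ester (loss of isobutene) should occur together, while the cinnamate ester, the E-alkene and C2, which meets no base that could enolise it, are stable to acid at room temperature.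

**Compound list**
1 | caffeic acid | O=C(O)/C=C/c1ccc(O)c(O)c1 | starting material
2 | methoxymethyl (E)-3-[3,4-bis(methoxymethoxy)phenyl]acrylate | COCOC(=O)/C=C/c1ccc(OCOC)c(OCOC)c1 | intermediate (not isolated)
3 | (E)-3-[3,4-bis(methoxymethoxy)phenyl]acrylic acid | O=C(O)/C=C/c1ccc(OCOC)c(OCOC)c1 | intermediate
4 | tert-butyl 2-(diethoxyphosphoryl)acetate | CCOP(=O)(CC(=O)OC(C)(C)C)OCC | starting material
5 | tert-butyl 2-diazo-2-(diethoxyphosphoryl)acetate | CCOP(=O)(OCC)C(=[N+]=[N-])C(=O)OC(C)(C)C | intermediate
6 | tert-butyl 2-(diethoxyphosphoryl)-2-{[(E)-3-(3,4-bis(methoxymethoxy)phenyl)acryloyl]oxy}acetate (racemic) | CCOP(=O)(OCC)C(OC(=O)/C=C/c1ccc(OCOC)c(OCOC)c1)C(=O)OC(C)(C)C | intermediate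
7 | vanillin | COc1cc(C=O)ccc1O | starting material
8 | 3-methoxy-4-(methoxymethoxy)benzaldehyde | COCOc1ccc(C=O)cc1OC | intermediate
9 | tert-butyl 2-{[(E)-3-(3,4-bis(methoxymethoxy)phenyl)acryloyl]oxy}-3-[3-methoxy-4-(methoxymethoxy)phenyl]acrylate (E/Z mixture at C2=C3) | COCOc1ccc(C=C(OC(=O)/C=C/c2ccc(OCOC)c(OCOC)c2)C(=O)OC(C)(C)C)cc1OC | intermediate
10 | tert-butyl (R)-2-{[(E)-3-(3,4-bis(methoxymethoxy)phenyl)acryloyl]oxy}-3-[3-methoxy-4-(methoxymethoxy)phenyl]propanoate | COCOc1ccc(C[C@@H](OC(=O)/C=C/c2ccc(OCOC)c(OCOC)c2)C(=O)OC(C)(C)C)cc1OC | intermediate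
11 | clinopodic acid B, (R) | COc1cc(C[C@@H](OC(=O)/C=C/c2ccc(O)c(O)c2)C(=O)O)ccc1O | target

Total step count: 7. Longest linear sequence: 5 steps (steps 1, 3, 5, 6, 7).

**Steps most likely to fail**

1. Step 6. The caffeoyl C=C could be reduced alongside or after the enol ester, or facial discrimination could fall when the extended cinnamoyl group is the chelating acyl group. The fallback sets out from 5 and comes back at 10, and sets the stereocentre on a substrate with no second alkene before the caffeoyl group is attached. Rh2(OAc)4-catalysed O–H insertion of acetic acid into 5 would give tert-butyl 2-acetoxy-2-(diethoxyphosphoryl)acetate F1. Olefination of 8 with F1 (LiCl, DBU) would give the enol acetate F2. The same rhodium–bisphospholane hydrogenation would give the (R)-acetoxy ester F3. K2CO3 in MeOH at 0 °C would free the (R)-hydroxy ester F4, and Steglich esterification of F4 with 3 (EDC·HCl, DMAP) would give 10.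

2. Step 5. The caffeoyl group could be transferred from the phosphonate anion, or the enol ester product cleaved by the amidine, in competition with olefination. The fallback sets out from 8 and comes back at 9, and builds the enol ester by O-acylation instead of olefination. Erlenmeyer condensation of 8 with N-acetylglycine (Ac2O, NaOAc, 100 °C) would give the azlactone F5. Aqueous NaOH at reflux followed by cold acidification would give the arylpyruvic acid F6. N,N-dimethylformamide di-tert-butyl acetal in toluene at 80 °C would give its tert-butyl ester F7, which is largely enolised. O-acylation of that enol with 3 (EDC·HCl, DMAP) would give 9, mainly as the Z isomer.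

3. Step 3. The carbenoid could be diverted to cyclopropanation of the cinnamate, to ylide formation at the acetal oxygens or to dimerisation, instead of O–H insertion. The fallback sets out from 3 and comes back at 6, and forms the acyl–oxygen bond instead of the C2–O bond. Pudovik addition of diethyl phosphite to commercial tert-butyl glyoxylate (Et3N cat.) would give the hydroxyphosphonate F8, and Steglich esterification of F8 with 3 (EDC·HCl, DMAP) would give 6.

**Further compounds**
F1 | step 6 | tert-butyl 2-acetoxy-2-(diethoxyphosphoryl)acetate | CCOP(=O)(OCC)C(OC(C)=O)C(=O)OC(C)(C)C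
F2 | step 6 | tert-butyl 2-acetoxy-3-[3-methoxy-4-(methoxymethoxy)phenyl]acrylate (E/Z mixture) | COCOc1ccc(C=C(OC(C)=O)C(=O)OC(C)(C)C)cc1OC
F3 | step 6 | tert-butyl (R)-2-acetoxy-3-[3-methoxy-4-(methoxymethoxy)phenyl]propanoate | COCOc1ccc(C[C@@H](OC(C)=O)C(=O)OC(C)(C)C)cc1OC
F4 | step 6 | tert-butyl (R)-2-hydroxy-3-[3-methoxy-4-(methoxymethoxy)phenyl]propanoate | COCOc1ccc(C[C@@H](O)C(=O)OC(C)(C)C)cc1OC
F5 | step 5 | (Z)-4-[3-methoxy-4-(methoxymethoxy)benzylidene]-2-methyloxazol-5(4H)-one | COCOc1ccc(/C=C2\N=C(C)OC2=O)cc1OC
F6 | step 5 | 3-[3-methoxy-4-(methoxymethoxy)phenyl]-2-oxopropanoic acid | COCOc1ccc(CC(=O)C(=O)O)cc1OC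
F7 | step 5 | tert-butyl 3-[3-methoxy-4-(methoxymethoxy)phenyl]-2-oxopropanoate | COCOc1ccc(CC(=O)C(=O)OC(C)(C)C)cc1OC
F8 | step 3 | tert-butyl 2-(diethoxyphosphoryl)-2-hydroxyacetate | CCOP(=O)(OCC)C(O)C(=O)OC(C)(C)C
A1 | direct plan | (E)-3-[3,4-bis(tert-butyldimethylsilyloxy)phenyl]acrylic acid | O=C(O)/C=C/c1ccc(O[Si](C)(C)C(C)(C)C)c(O[Si](C)(C)C(C)(C)C)c1
A2 | direct plan | bis{(E)-3-[3,4-bis(tert-butyldimethylsilyloxy)phenyl]acryloyl} peroxide | O=C(/C=C/c1ccc(O[Si](C)(C)C(C)(C)C)c(O[Si](C)(C)C(C)(C)C)c1)OOC(=O)/C=C/c1ccc(O[Si](C)(C)C(C)(C)C)c(O[Si](C)(C)C(C)(C)C)c1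
A3 | direct plan | (E)-3-[4-(tert-butyldimethylsilyloxy)-3-methoxyphenyl]acrylaldehyde | COc1cc(/C=C/C=O)ccc1O[Si](C)(C)C(C)(C)C
A4 | direct plan | (R)-1-[4-(tert-butyldimethylsilyloxy)-3-methoxyphenyl]-3-oxopropan-2-yl (E)-3-[3,4-bis(tert-butyldimethylsilyloxy)phenyl]acrylate | COc1cc(C[C@@H](OC(=O)/C=C/c2ccc(O[Si](C)(C)C(C)(C)C)c(O[Si](C)(C)C(C)(C)C)c2)C=O)ccc1O[Si](C)(C)C(C)(C)C
A5 | direct plan | (R)-2-{[(E)-3-(3,4-bis(tert-butyldimethylsilyloxy)phenyl)acryloyl]oxy}-3-[4-(tert-butyldimethylsilyloxy)-3-methoxyphenyl]propanoic acid | COc1cc(C[C@@H](OC(=O)/C=C/c2ccc(O[Si](C)(C)C(C)(C)C)c(O[Si](C)(C)C(C)(C)C)c2)C(=O)O)ccc1O[Si](C)(C)C(C)(C)C
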